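**Retrosynth­etic overview**

1. The route rests on the doubly allylic C2 methylene between the two Z-trisubstituted alkenes C1=C10 and C3=C4 of the ten-membered ring. The C2–C3 bond is cut to a primary Z allylic chloride (C2) and a Z alkenylstannane (C3), so the carbocycle (second ring) is closed last by an intramolecular Stille coupling.
2. The cis-fused α-methylene-γ-lactone (first ring) is made earlier: a (diethoxyphosphoryl)acetate tethered on O6 opens a cis C7–C8 epoxide at C7 with inversion and is then methylenated, which leaves O8 free for the epoxy ester.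
3. The epoxy alcohol comes from a Z C7=C8 allylic alcohol by hydroxyl-directed epoxidation; that alcohol comes from asymmetric alkynylation of a C3–C6 aldehyde with a C7–C2 alkyne (C6–C7 bond) and semihydrogenation.
4. Pieces: C3–C6 from but-3-yn-1-ol (anti-carboalumination sets Z C3=C4); C7–C2 from 3-(trimethylsilyl)propynal and methyl propiolate (asymmetric alkynylation sets C9, syn-carbocupration sets Z C1=C10); the epoxy acid from tiglic acid (asymmetric epoxidation).
5. End game after ring closure: O9 desilylation and acetylation.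

Key step: step 21

Remark (locants): C1–C10 are the ring carbons (C2 and C5 methylenes), C6 the lactone O–CH, C7 the ring-fusion CH, C8 the epoxy-ester CH, C9 the acetoxy CH, C11=C13 the exocyclic methylene, C12 the lactone carbonyl. These locants are used for all intermediates; CIP descriptors in names refer to each compound's own chain numbering.

Assumption: the sense of induction of the two zinc–ProPhenol alkynylations is set by the choice of ligand antipode, to be fixed by Mosher ester analysis of 8 and 13.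

**Route**

Step 1
Reactants: 1 but-3-yn-1-ol
Product: 3 (Z)-4-bromo-3-methylbut-3-en-1-ol, via chelated alkenylalane 2 (not isolated)
Conditions: Me3Al (3 equiv), Cp2ZrCl2 (0.25 equiv), (CH2Cl)2, 23 °C then reflux; NBS, THF, −30 to 0 °C
Reagents that add atoms: trimethylaluminium C[Al](C)C; N-bromosuccinimide O=C1CCC(=O)N1Br
Why: Zirconium-catalysed carboalumination (Negishi) puts methyl on the internal alkyne carbon, heating lets the alkenylalane isomerise to the alkoxide-chelated six-membered alane, and bromodealumination with retention should give the Z bromide (CH2 and Br cis).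

Step 2
Reactants: 3 (Z)-4-bromo-3-methylbut-3-en-1-ol
Product: 4 (Z)-4-bromo-3-methylbut-3-enal
Conditions: Dess–Martin periodinane, NaHCO3, CH2Cl2, 0 °C; used at once
Reagents that add atoms: none
Why: Dess–Martin oxidation is neutral and fast, so the β,γ-unsaturated aldehyde should form without migration of the double bond into conjugation.

Step 3
Reactants: 5 3-(trimethylsilyl)prop-2-ynal; 6 methyl prop-2-ynoate (3 equiv)
Product: 8 methyl (4S)-4-hydroxy-6-(trimethylsilyl)hexa-2,5-diynoate, via zinc alkynylide 7 (not isolated)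
Conditions: Me2Zn, ProPhenol ligand (cat., antipode giving 4S), Ph3P=O (cat.), toluene, 0 °C
Reagents that add atoms: none
Why: Catalytic asymmetric alkynylzinc addition in the chiral dizinc–ProPhenol pocket selects one aldehyde face and should set the carbinol (later C9) as 4S.

Step 4
Reactants: 8 methyl (4S)-4-hydroxy-6-(trimethylsilyl)hexa-2,5-diynoate
Product: 9 methyl (4S)-4-[(tert-butyldimethylsilyl)oxy]-6-(trimethylsilyl)hexa-2,5-diynoate
Conditions: TBSCl, imidazole, DMF, 0 °C to rt
Reagents that add atoms: tert-butyldimethylsilyl chloride CC(C)(C)[Si](C)(C)Cl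
Why: Standard silylation of a secondary propargylic alcohol under weakly basic conditions leaves the stereocentre untouched.

Step 5
Reactants: 9 methyl (4S)-4-[(tert-butyldimethylsilyl)oxy]-6-(trimethylsilyl)hexa-2,5-diynoate
Product: 10 methyl (2Z,4S)-4-[(tert-butyldimethylsilyl)oxy]-3-methyl-6-(trimethylsilyl)hex-2-en-5-ynoate
Conditions: Me2CuLi (from MeLi and CuI), THF, −78 °C; NH4Cl/MeOH quench at −78 °C
Reagents that add atoms: lithium dimethylcuprate [Li+].C[Cu-]C
Why: Syn carbocupration (conjugate addition) of the ynoate places methyl and hydrogen cis, so cold protonation of the alkenylcuprate with retention should give the Z enoate with C9 and the ester cis.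

Step 6
Reactants: 10 methyl (2Z,4S)-4-[(tert-butyldimethylsilyl)oxy]-3-methyl-6-(trimethylsilyl)hex-2-en-5-ynoate
Product: 11 methyl (2Z,4R)-4-[(tert-butyldimethylsilyl)oxy]-3-methylhex-2-en-5-ynoate
Conditions: K2CO3 (cat.), MeOH, 0 °C
Reagents that add atoms: none
Why: Methanolysis of the alkynyl C–Si bond (protodesilylation) is selective over the O-silyl ether and the methyl ester; the descriptor changes only through CIP priorities.

Step 7
Reactants: 11 methyl (2Z,4R)-4-[(tert-butyldimethylsilyl)oxy]-3-methylhex-2-en-5-ynoate (excess, recovered); 4 (Z)-4-bromo-3-methylbut-3-enal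
Product: 13 methyl (2Z,4S,7S,9Z)-10-bromo-4-[(tert-butyldimethylsilyl)oxy]-7-hydroxy-3,9-dimethyldeca-2,9-dien-5-ynoate, via zinc alkynylide 12 (not isolated)
Conditions: Me2Zn, ProPhenol ligand (cat., antipode giving 7S), Ph3P=O (cat.), toluene, 0 °C
Reagents that add atoms: none
Why: A second zinc–ProPhenol asymmetric alkynylation, amine-free and only weakly basic, forms C6–C7 and should set C6 under catalyst control, while any C9 epimer carried from step 3 becomes a separable diastereomer.

Step 8
Reactants: 13 methyl (2Z,4S,7S,9Z)-10-bromo-4-[(tert-butyldimethylsilyl)oxy]-7-hydroxy-3,9-dimethyldeca-2,9-dien-5-ynoate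
Product: 14 methyl (2Z,4R,5Z,7S,9Z)-10-bromo-4-[(tert-butyldimethylsilyl)oxy]-7-hydroxy-3,9-dimethyldeca-2,5,9-trienoate
Conditions: H2 (1 atm), Pd/CaCO3 poisoned with Pb(OAc)2 (Lindlar catalyst), quinoline, EtOAc, rt
Reagents that add atoms: none
Why: Lindlar semihydrogenation adds H2 syn to the alkyne to give the Z C7=C8 alkene, and the trisubstituted enoate and the alkenyl bromide should be left untouched at 1 atm.

Step 9
Reactants: 14 methyl (2Z,4R,5Z,7S,9Z)-10-bromo-4-[(tert-butyldimethylsilyl)oxy]-7-hydroxy-3,9-dimethyldeca-2,5,9-trienoate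
Product: 15 methyl (2Z,4S,5R,6R,7S,9Z)-10-bromo-4-[(tert-butyldimethylsilyl)oxy]-5,6-epoxy-7-hydroxy-3,9-dimethyldeca-2,9-dienoate
Conditions: mCPBA, NaHCO3, CH2Cl2, 0 °C
Reagents that add atoms: 3-chloroperoxybenzoic acid O=C(OO)c1cccc(Cl)c1
Why: In this hydroxyl-directed peracid epoxidation, allylic 1,3-strain holds the C6–H in the alkene plane, so the hydrogen-bonded peracid attacks syn to the C6 hydroxyl (threo) and anti to the C9 silyl ether to give the cis epoxide, while the electron-poor enoate and bromoalkene should not react.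

Step 10
Reactants: 15 methyl (2Z,4S,5R,6R,7S,9Z)-10-bromo-4-[(tert-butyldimethylsilyl)oxy]-5,6-epoxy-7-hydroxy-3,9-dimethyldeca-2,9-dienoate
Product: 16 (2Z,4S,5R,6R,7S,9Z)-10-bromo-4-[(tert-butyldimethylsilyl)oxy]-5,6-epoxy-3,9-dimethyldeca-2,9-diene-1,7-diol
Conditions: i-Bu2AlH (DIBAL-H), CH2Cl2, −78 °C; Rochelle salt
Reagents that add atoms: none
Why: Low-temperature DIBAL-H reduction takes the enoate to the primary allylic alcohol by 1,2-hydride delivery, keeping the Z alkene, and the epoxide should not be opened at −78 °C.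

Step 11
Reactants: 16 (2Z,4S,5R,6R,7S,9Z)-10-bromo-4-[(tert-butyldimethylsilyl)oxy]-5,6-epoxy-3,9-dimethyldeca-2,9-diene-1,7-diol
Product: 17 (2Z,4S,5R,6R,7S,9Z)-10-bromo-4-[(tert-butyldimethylsilyl)oxy]-5,6-epoxy-3,9-dimethyl-1-[(triethylsilyl)oxy]deca-2,9-dien-7-ol
Conditions: Et3SiCl (1.05 equiv), imidazole, CH2Cl2, −78 °C
Reagents that add atoms: chlorotriethylsilane CC[Si](Cl)(CC)CC
Why: Kinetic silylation should take the unhindered primary allylic hydroxyl (C2) in preference to the hindered secondary epoxy alcohol (C6).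

Step 12
Reactants: 17 (2Z,4S,5R,6R,7S,9Z)-10-bromo-4-[(tert-butyldimethylsilyl)oxy]-5,6-epoxy-3,9-dimethyl-1-[(triethylsilyl)oxy]deca-2,9-dien-7-ol; 18 (diethoxyphosphoryl)acetic acid
Product: 19 O6 (diethoxyphosphoryl)acetate of 17
Conditions: DCC, DMAP (cat.), CH2Cl2, 0 °C to rt
Reagents that add atoms: none
Why: Steglich esterification of the secondary alcohol installs C11 and C12 as a tethered carbon nucleophile that also carries the handle for the later olefination.

Step 13
Reactants: 19 O6 (diethoxyphosphoryl)acetate of 17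
Product: 20 C3 tributylstannane corresponding to 19
Conditions: (Bu3Sn)2, Pd(PPh3)4 (cat.), toluene, 100 °C
Reagents that add atoms: hexabutylditin CCCC[Sn](CCCC)(CCCC)[Sn](CCCC)(CCCC)CCCC
Why: Palladium-catalysed stannylation of the alkenyl bromide (oxidative addition, tin–tin transmetallation, reductive elimination) keeps the Z geometry and is placed after the peracid step, which an alkenylstannane would not survive.

Step 14
Reactants: 20 C3 tributylstannane corresponding to 19
Product: 22 cis-fused α-methylene-γ-lactone with free C8 hydroxyl, via phosphono lactone 21 (not isolated)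
Conditions: NaH (1.05 equiv), THF, 0 to 45 °C; then paraformaldehyde, rt
Reagents that add atoms: formaldehyde C=O
Why: The sodium phosphonoacetate attacks the neighbouring epoxide carbon C7 in a 5-exo-tet SN2 opening with inversion while C8 keeps its oxygen, which sets the cis lactone and the C7/C8 relationship stereospecifically, and the α-phosphono lactone anion then undergoes Horner–Wadsworth–Emmons methylenation with formaldehyde in the same flask.

Step 15
Reactants: 23 tiglic acid
Product: 24 (E)-2-methylbut-2-en-1-ol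
Conditions: LiAlH4, Et2O, 0 °C
Reagents that add atoms: none
Why: Hydride reduction of the carboxylic acid to the primary allylic alcohol keeps the E trisubstituted alkene.

Step 16
Reactants: 24 (E)-2-methylbut-2-en-1-ol
Product: 25 [(2R,3R)-2,3-dimethyloxiran-2-yl]methanol
Conditions: Ti(OiPr)4 (cat.), D-(−)-diisopropyl tartrate (cat.), t-BuOOH, 4 Å MS, CH2Cl2, −20 °C
Reagents that add atoms: tert-butyl hydroperoxide CC(C)(C)OO
Why: In this Sharpless asymmetric epoxidation, the D-(−)-tartrate delivers oxygen to the alkene face that gives the 2R,3R epoxy alcohol with the two methyl groups cis.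

Step 17
Reactants: 25 [(2R,3R)-2,3-dimethyloxiran-2-yl]methanol
Product: 26 (2S,3R)-2,3-dimethyloxirane-2-carboxylic acid
Conditions: RuCl3 (cat.), NaIO4, CCl4/MeCN/H2O, rt
Reagents that add atoms: water O
Why: Ruthenium tetroxide oxidation (catalytic RuCl3 with periodate) takes the primary alcohol to the acid without opening the epoxide; the C2 descriptor changes only through CIP priorities.

Step 18
Reactants: 22 cis-fused α-methylene-γ-lactone with free C8 hydroxyl; 26 (2S,3R)-2,3-dimethyloxirane-2-carboxylic acid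
Product: 28 C8 (2S,3R)-2,3-dimethyloxirane-2-carboxylate of 22, via mixed anhydride 27 (not isolated)
Conditions: 2,4,6-trichlorobenzoyl chloride, Et3N, THF, 0 °C; then 22, DMAP, toluene, rt
Reagents that add atoms: none
Why: Yamaguchi esterification through the mixed anhydride should acylate the hindered secondary C8 hydroxyl with the α-quaternary epoxy acid quickly enough to outrun lactone migration.

Step 19
Reactants: 28 C8 (2S,3R)-2,3-dimethyloxirane-2-carboxylate of 22
Product: 29 C2 allylic alcohol (triethylsilyl group removed)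
Conditions: PPTS, MeOH/CH2Cl2, 0 °C
Reagents that add atoms: none
Why: Mild acid methanolysis cleaves the primary triethylsilyl ether selectively over the secondary tert-butyldimethylsilyl ether and is too weak to protodestannylate the alkene or open the glycidic ester.

Step 20
Reactants: 29 C2 allylic alcohol
Product: 31 stannane allylic chloride (cyclisation precursor), via allylic mesylate 30 (not isolated)
Conditions: MsCl, 2,4,6-collidine, LiCl, DMF, 0 °C
Reagents that add atoms: lithium chloride [Li+].[Cl-]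
Why: Mesylation with in situ SN2 chloride displacement at the primary allylic carbon should give the chloride without allylic transposition or loss of Z geometry, and no electrophilic halogen is present to attack the stannane.

Step 21
Reactants: 31 stannane allylic chloride
Product: 32 9-O-tert-butyldimethylsilyl macrocycle
Conditions: Pd2(dba)3 (20 mol%), AsPh3 (80 mol%), degassed THF, 1 mM by slow addition, 60 °C
Reagents that add atoms: none
Why: Zerovalent palladium ionises the primary allylic C2–Cl bond to an η3-allyl complex over C2–C1–C10, the C3 stannane transmetallates onto palladium (helped by the weakly bound AsPh3), and reductive elimination at the unhindered C2 terminus forms C2–C3; the closest known reaction type is the Stille coupling of allylic halides with alkenylstannanes in its macrocyclising form. The ten-membered ring closes in the reductive elimination from a palladacycle that holds both chain ends, and the cis-fused lactone and the two Z alkenes fold the chain so that C2 and C3 can meet. No stereocentre is created, and C6–C9, the lactone and the epoxy ester are spectators under neutral conditions. The step needs linear (C2) rather than branched (C10) coupling, retention of both Z geometries and cyclisation rather than oligomerisation: the trisubstituted C10 terminus disfavours branched coupling, syn–anti exchange would need an η1 palladium on tertiary C10, alkenyl transfer from tin is stereoretentive, and high dilution with slow addition suppresses intermolecular coupling. O9 is kept as a silyl ether so that no second allylic leaving group competes for palladium.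

Step 22
Reactants: 32 9-O-tert-butyldimethylsilyl macrocycle
Product: 33 9-hydroxy macrocycle
Conditions: HF·pyridine, pyridine, THF, 0 °C to rt
Reagents that add atoms: none
Why: Buffered HF·pyridine cleaves the hindered allylic silyl ether under non-basic conditions, which avoids acyl migration from O8 and lactone relocation.

Step 23
Reactants: 33 9-hydroxy macrocycle
Product: 34 target CNP0188864.1
Conditions: Ac2O, pyridine, DMAP (cat.), CH2Cl2, 0 °C
Reagents that add atoms: acetic anhydride CC(=O)OC(C)=O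
Why: DMAP-catalysed acetylation of the C9 secondary alcohol completes the target without touching any stereocentre.

**Compound list**

1 | but-3-yn-1-ol | C#CCCO | starting material
2 | chelated (Z)-alkenylalane (2,4-dimethyl-5,6-dihydro-2H-1,2-oxaluminine) | CC1=C[Al](C)OCC1 | intermediate
3 | (Z)-4-bromo-3-methylbut-3-en-1-ol | OCC/C(C)=C\Br | intermediate
4 | (Z)-4-bromo-3-methylbut-3-enal | O=CC/C(C)=C\Br | intermediate
5 | 3-(trimethylsilyl)prop-2-ynal | C[Si](C)(C)C#CC=O | starting material
6 | methyl prop-2-ynoate | C#CC(=O)OC | starting material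
7 | methyl 3-(methylzincio)prop-2-ynoate | C[Zn]C#CC(=O)OC | intermediate
8 | methyl (4S)-4-hydroxy-6-(trimethylsilyl)hexa-2,5-diynoate | C[Si](C)(C)C#C[C@@H](O)C#CC(=O)OC | intermediate
9 | methyl (4S)-4-[(tert-butyldimethylsilyl)oxy]-6-(trimethylsilyl)hexa-2,5-diynoate | C[Si](C)(C)C#C[C@@H](O[Si](C)(C)C(C)(C)C)C#CC(=O)OC | intermediate
10 | methyl (2Z,4S)-4-[(tert-butyldimethylsilyl)oxy]-3-methyl-6-(trimethylsilyl)hex-2-en-5-ynoate | C[Si](C)(C)C#C[C@@H](O[Si](C)(C)C(C)(C)C)/C(C)=C\C(=O)OC | intermediate
11 | methyl (2Z,4R)-4-[(tert-butyldimethylsilyl)oxy]-3-methylhex-2-en-5-ynoate | C#C[C@@H](O[Si](C)(C)C(C)(C)C)/C(C)=C\C(=O)OC | intermediate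
12 | methylzinc alkynylide of 11 | C[Zn]C#C[C@@H](O[Si](C)(C)C(C)(C)C)/C(C)=C\C(=O)OC | intermediate
13 | methyl (2Z,4S,7S,9Z)-10-bromo-4-[(tert-butyldimethylsilyl)oxy]-7-hydroxy-3,9-dimethyldeca-2,9-dien-5-ynoate | O[C@@H](C/C(C)=C\Br)C#C[C@@H](O[Si](C)(C)C(C)(C)C)/C(C)=C\C(=O)OC | intermediate
14 | methyl (2Z,4R,5Z,7S,9Z)-10-bromo-4-[(tert-butyldimethylsilyl)oxy]-7-hydroxy-3,9-dimethyldeca-2,5,9-trienoate | O[C@@H](C/C(C)=C\Br)/C=C\[C@@H](O[Si](C)(C)C(C)(C)C)/C(C)=C\C(=O)OC | intermediate
15 | methyl (2Z,4S,5R,6R,7S,9Z)-10-bromo-4-[(tert-butyldimethylsilyl)oxy]-5,6-epoxy-7-hydroxy-3,9-dimethyldeca-2,9-dienoate (cis C7–C8 epoxide, threo to the C6 hydroxyl) | O[C@@H](C/C(C)=C\Br)[C@H]1O[C@H]1[C@@H](O[Si](C)(C)C(C)(C)C)/C(C)=C\C(=O)OC | intermediate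
16 | (2Z,4S,5R,6R,7S,9Z)-10-bromo-4-[(tert-butyldimethylsilyl)oxy]-5,6-epoxy-3,9-dimethyldeca-2,9-diene-1,7-diol | O[C@@H](C/C(C)=C\Br)[C@H]1O[C@H]1[C@@H](O[Si](C)(C)C(C)(C)C)/C(C)=C\CO | intermediate
17 | (2Z,4S,5R,6R,7S,9Z)-10-bromo-4-[(tert-butyldimethylsilyl)oxy]-5,6-epoxy-3,9-dimethyl-1-[(triethylsilyl)oxy]deca-2,9-dien-7-ol | O[C@@H](C/C(C)=C\Br)[C@H]1O[C@H]1[C@@H](O[Si](C)(C)C(C)(C)C)/C(C)=C\CO[Si](CC)(CC)CC | intermediate
18 | (diethoxyphosphoryl)acetic acid | CCOP(=O)(OCC)CC(=O)O | starting material
19 | O6 (diethoxyphosphoryl)acetate of 17 (stereocentres as in 17) | CCOP(=O)(OCC)CC(=O)O[C@@H](C/C(C)=C\Br)[C@H]1O[C@H]1[C@@H](O[Si](C)(C)C(C)(C)C)/C(C)=C\CO[Si](CC)(CC)CC | intermediate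
20 | C3 tributylstannane corresponding to 19 (Z C3=C4 kept) | CCOP(=O)(OCC)CC(=O)O[C@@H](C/C(C)=C\[Sn](CCCC)(CCCC)CCCC)[C@H]1O[C@H]1[C@@H](O[Si](C)(C)C(C)(C)C)/C(C)=C\CO[Si](CC)(CC)CC | intermediate
21 | cis-β,γ-disubstituted α-(diethoxyphosphoryl)-γ-lactone (lactone O on C6, free C8–OH, 9-OTBS, 2-OTES, 3-SnBu3; mixture at C11) | CCOP(=O)(OCC)C1C(=O)O[C@@H](C/C(C)=C\[Sn](CCCC)(CCCC)CCCC)[C@H]1[C@@H](O)[C@@H](O[Si](C)(C)C(C)(C)C)/C(C)=C\CO[Si](CC)(CC)CC | intermediate
22 | cis-fused α-methylene-γ-lactone with free C8 hydroxyl (9-OTBS, 2-OTES, 3-SnBu3) | C=C1C(=O)O[C@@H](C/C(C)=C\[Sn](CCCC)(CCCC)CCCC)[C@H]1[C@@H](O)[C@@H](O[Si](C)(C)C(C)(C)C)/C(C)=C\CO[Si](CC)(CC)CC | intermediate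
23 | tiglic acid | C/C=C(\C)C(=O)O | starting material
24 | (E)-2-methylbut-2-en-1-ol | C/C=C(\C)CO | intermediate
25 | [(2R,3R)-2,3-dimethyloxiran-2-yl]methanol | OC[C@@]1(C)O[C@@H]1C | intermediate
26 | (2S,3R)-2,3-dimethyloxirane-2-carboxylic acid | O=C(O)[C@@]1(C)O[C@@H]1C | intermediate
27 | mixed anhydride of 26 with 2,4,6-trichlorobenzoic acid | O=C(OC(=O)[C@@]1(C)O[C@@H]1C)c1c(Cl)cc(Cl)cc1Cl | intermediate
28 | C8 (2S,3R)-2,3-dimethyloxirane-2-carboxylate of 22 | C=C1C(=O)O[C@@H](C/C(C)=C\[Sn](CCCC)(CCCC)CCCC)[C@H]1[C@@H](OC(=O)[C@@]2(C)O[C@@H]2C)[C@@H](O[Si](C)(C)C(C)(C)C)/C(C)=C\CO[Si](CC)(CC)CC | intermediate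
29 | C2 allylic alcohol corresponding to 28 | C=C1C(=O)O[C@@H](C/C(C)=C\[Sn](CCCC)(CCCC)CCCC)[C@H]1[C@@H](OC(=O)[C@@]2(C)O[C@@H]2C)[C@@H](O[Si](C)(C)C(C)(C)C)/C(C)=C\CO | intermediate
30 | C2 allylic mesylate corresponding to 29 | C=C1C(=O)O[C@@H](C/C(C)=C\[Sn](CCCC)(CCCC)CCCC)[C@H]1[C@@H](OC(=O)[C@@]2(C)O[C@@H]2C)[C@@H](O[Si](C)(C)C(C)(C)C)/C(C)=C\COS(C)(=O)=O | intermediate
31 | stannane allylic chloride (cyclisation precursor) | C=C1C(=O)O[C@@H](C/C(C)=C\[Sn](CCCC)(CCCC)CCCC)[C@H]1[C@@H](OC(=O)[C@@]2(C)O[C@@H]2C)[C@@H](O[Si](C)(C)C(C)(C)C)/C(C)=C\CCl | intermediate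
32 | 9-O-tert-butyldimethylsilyl macrocycle (ten-membered ring with Z C1=C10 and Z C3=C4, 6,12-lactone, 8-O-epoxy ester) | C=C1C(=O)O[C@H]2C/C(C)=C\C/C=C(/C)[C@H](O[Si](C)(C)C(C)(C)C)[C@H](OC(=O)[C@@]3(C)O[C@@H]3C)[C@@H]12 | intermediate
33 | 9-hydroxy macrocycle | C=C1C(=O)O[C@H]2C/C(C)=C\C/C=C(/C)[C@H](O)[C@H](OC(=O)[C@@]3(C)O[C@@H]3C)[C@@H]12 | intermediate
34 | CNP0188864.1: (6S,7S,8R,9S)-9-acetoxy-8-[(2S,3R)-2,3-dimethyloxirane-2-carbonyloxy]-(1(10)Z,3Z)-germacra-1(10),3,11(13)-trien-12,6-olide | C=C1C(=O)O[C@H]2C/C(C)=C\C/C=C(/C)[C@H](OC(C)=O)[C@H](OC(=O)[C@@]3(C)O[C@@H]3C)[C@@H]12 | target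

**Totals**

Total step count: 23.
Longest linear sequence: 18 steps (steps 3–14 and 18–23, from 5 and 6).

**Steps most likely to fail**

Step 21. The process at risk is slow transfer of the alkenyl group from tin to the π-allylpalladium intermediate in a strained ten-membered closure. That would leave time for intermolecular coupling to oligomers or for β-hydride loss to a diene. The fallback replaces tin by boron and closes the ring by a Suzuki–Miyaura coupling. It sets out from bromide 19: Miyaura borylation (B2pin2, PdCl2(PPh3)2, PPh3, KOPh, toluene, 50 °C) should give the alkenyl pinacolboronate F1. The operations of steps 14, 18, 19 and 20 applied to the boron series should give the hydroxy lactone F2, the epoxy ester F3, the allylic alcohol F4 and the boronate allylic chloride F5. Fluoride-promoted intramolecular allyl–alkenyl coupling of F5 (Pd(PPh3)4, CsF, THF, 1 mM, 50 °C) comes back to the route at 32.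

Step 14. The process at risk is slow epoxide opening by the phosphonate-stabilised anion, because the ester tether must first rotate into the s-cis geometry of a lactone. Prolonged exposure to base could then let the freed C8 alkoxide relocate the lactone to O8, or let the anion react intermolecularly. The fallback uses a non-stabilised lithium enolate and adds the methylene afterwards. It sets out from 17: acetylation (Ac2O, pyridine, DMAP) should give the epoxy acetate F6, and stannylation as in step 13 the stannane F7. LiHMDS in THF (−78 to −20 °C) should close the lactone by 5-exo opening of the epoxide at C7 with inversion, giving the saturated hydroxy lactone F8. Its dianion (LDA, 2.2 equiv, THF, −78 °C) with dimethylmethyleneammonium iodide should give the Mannich base F9. Quaternisation with MeI and elimination with NaHCO3 come back to the route at 22.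

Step 7. The process at risk is enolisation of aldehyde 4 by the zinc alkoxide catalyst, with migration of the C3=C4 double bond into conjugation, together with incomplete facial control at C6. The fallback separates bond formation from stereocontrol by oxidation and asymmetric reduction. It sets out from 11 and 4: ligand-free addition of zinc alkynylide 12 (Me2Zn, toluene, −20 °C) should give 13 together with its C6 epimer F10. Dess–Martin oxidation of the mixture should give the ynone F11. Noyori asymmetric transfer hydrogenation (RuCl[(S,S)-TsDPEN](p-cymene) or its antipode as required, i-PrOH, rt) comes back to the route at 13 with C6 set by the catalyst.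

Further compounds

F1 | step 21 | alkenyl pinacolboronate corresponding to 20 | CCOP(=O)(OCC)CC(=O)O[C@@H](C/C(C)=C\B1OC(C)(C)C(C)(C)O1)[C@H]2O[C@H]2[C@@H](O[Si](C)(C)C(C)(C)C)/C(C)=C\CO[Si](CC)(CC)CC
F2 | step 21 | boronate hydroxy lactone corresponding to 22 | C=C1C(=O)O[C@@H](C/C(C)=C\B2OC(C)(C)C(C)(C)O2)[C@H]1[C@@H](O)[C@@H](O[Si](C)(C)C(C)(C)C)/C(C)=C\CO[Si](CC)(CC)CC
F3 | step 21 | boronate epoxy ester corresponding to 28 | C=C1C(=O)O[C@@H](C/C(C)=C\B2OC(C)(C)C(C)(C)O2)[C@H]1[C@@H](OC(=O)[C@@]3(C)O[C@@H]3C)[C@@H](O[Si](C)(C)C(C)(C)C)/C(C)=C\CO[Si](CC)(CC)CC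
F4 | step 21 | boronate allylic alcohol corresponding to 29 | C=C1C(=O)O[C@@H](C/C(C)=C\B2OC(C)(C)C(C)(C)O2)[C@H]1[C@@H](OC(=O)[C@@]3(C)O[C@@H]3C)[C@@H](O[Si](C)(C)C(C)(C)C)/C(C)=C\CO
F5 | step 21 | boronate allylic chloride corresponding to 31 | C=C1C(=O)O[C@@H](C/C(C)=C\B2OC(C)(C)C(C)(C)O2)[C@H]1[C@@H](OC(=O)[C@@]3(C)O[C@@H]3C)[C@@H](O[Si](C)(C)C(C)(C)C)/C(C)=C\CCl
F6 | step 14 | O6 acetate of 17 | CC(=O)O[C@@H](C/C(C)=C\Br)[C@H]1O[C@H]1[C@@H](O[Si](C)(C)C(C)(C)C)/C(C)=C\CO[Si](CC)(CC)CC
F7 | step 14 | C3 tributylstannane corresponding to F6 | CC(=O)O[C@@H](C/C(C)=C\[Sn](CCCC)(CCCC)CCCC)[C@H]1O[C@H]1[C@@H](O[Si](C)(C)C(C)(C)C)/C(C)=C\CO[Si](CC)(CC)CC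
F8 | step 14 | saturated cis hydroxy lactone (C11 methylene) | C1C(=O)O[C@@H](C/C(C)=C\[Sn](CCCC)(CCCC)CCCC)[C@H]1[C@@H](O)[C@@H](O[Si](C)(C)C(C)(C)C)/C(C)=C\CO[Si](CC)(CC)CC
F9 | step 14 | α-(dimethylaminomethyl) lactone (Mannich base; mixture at C11) | CN(C)CC1C(=O)O[C@@H](C/C(C)=C\[Sn](CCCC)(CCCC)CCCC)[C@H]1[C@@H](O)[C@@H](O[Si](C)(C)C(C)(C)C)/C(C)=C\CO[Si](CC)(CC)CC
F10 | step 7 | C6 epimer of 13 | O[C@H](C/C(C)=C\Br)C#C[C@@H](O[Si](C)(C)C(C)(C)C)/C(C)=C\C(=O)OC
F11 | step 7 | ynone (C6 ketone) from 13 and F10 | O=C(C/C(C)=C\Br)C#C[C@@H](O[Si](C)(C)C(C)(C)C)/C(C)=C\C(=O)OC
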